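## Structural features

The target joins two polycycles through one spiro carbon. Ring A is a cyclohex-2-ene-1,4-dione, the 6,7-dihydro form of a 2,2-dimethyl-2H-chromene-5,8-dione with the pyran oxygen on C8a and a prenyl group on C6. The cage is a 4-oxatricyclo[4.3.1.0^3,7]dec-8-en-2-one: C1 bridgehead carbinol, C2 ketone, C3 prenylated quaternary carbon, O4–C5Me2 ether, C6 methine, C7 oxygenated bridgehead, C8=C9 enoate, C10 methylene. Ring A C7 is the spiro atom; it carries the acyloxy oxygen of the cage C8 carboxyl group and the ether oxygen of cage C7, so the link is a six-membered 1,3-dioxan-4-one, a mixed acylal. The four cage stereocentres (C1, C3, C6, C7) are contiguous and locked to one another by the cage, so one absolute centre fixes all. The spiro carbon stands next to the enolisable CH(prenyl) carbon C6 of ring A, and both of these can equilibrate. Fragile groups are the acylal (base opens it by beta-elimination from the ring A enolate, aqueous acid hydrolyses it), the tertiary alpha-ketol at C1/C2 (acyloin shift under base), the beta-alkoxy ketone C7–C3–C2 (retro-aldol), and the prenyl and chromene alkenes (strong acid, electrophilic oxidants). The real difficulty is cage C3, which is fully substituted by the ketone, the oxygenated bridgehead, a prenyl group and the ether oxygen that returns to C5, together with the spiro acylal. The key step exploits that C3 lies between the C2 carbonyl and C7 (a former carbonyl) and is bonded to O4, whose other partner C5 hangs on the neighbouring carbon C6. This is the pattern of a cyclic 1,3-dione whose C2 can act as a carbene carbon and whose C4 carries a CMe2–O–allyl arm.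

## Logic of the disconnections

35 is cut at the two C–O bonds of the ring A spiro carbon (ester oxygen and cage ether oxygen), giving 25 and 33. Both bonds are acetal-level bonds that form reversibly, and the cut separates the cage from ring A and removes two adjustable stereocentres. The forward step must acylate the vinylogous acid oxygen of 33 (to 34) and then add a tertiary alcohol to the activated quinone carbon without base, and the two ring A centres must settle by equilibration.

33 is cut at the C6–CH2 bond to 31 and 32, because C6 is the nucleophilic carbon of a vinylogous acid. 31 comes from 30 by O–Me cleavage. 30 is cut at C4–C4a and O1–C2 to 27 and 28 (chromene annulation on a hydroxyquinone), and 27 comes from 26 by hydrolysis of one methoxy group. This reduces ring A to a symmetrical commercial quinone. The demands are C- over O-alkylation in the prenylation and closure of the pyran through the oxygen that leaves a para-quinone.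

25 is traced through 24 to 23 (ester and silyl ether as the only protecting groups), and 23 is cut at cage C1–C9 and C7–C8 to 19 and 20. The two-carbon enoate bridge is the only part of the cage not present in the oxabicycle, and both bonds can form in one Michael–aldol sequence. The forward step must add the C3 enolate of 19 to 20 on the face of the one-carbon carbonyl bridge, and the vinyl anion must then reach that carbonyl.

19 is cut at the trisubstituted alkene to 17 and 18 (cross-metathesis), and 17 is traced through 15 to 14 by removing the oxygen at C3 of the bicyclooctane. This leaves a dione with a single enolisable position, so the regiochemistry of the oxidation is not in question. The oxidation must precede the metathesis, so that the oxidant meets only a terminal alkene besides the silyl enol ether.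

14 is cut at O6–C5 and C5–CH2 (through 13) to 12. This is the key disconnection: it removes one ring, two skeletal bonds and the quaternary centre, and leaves one stereocentre. The forward step needs the carbenoid to choose the ether oxygen over C–H bonds and the alkene, and the allyl group must be the unsubstituted one so that the shift delivers a linear chain.

12 is traced to 11 (diazo transfer), 11 to 10 (alcohol oxidation) and 10 to 8 (beta-oxygenation of the enone). The second carbonyl is therefore placed next to the stereocentre by the position of the enone alkene. These steps must be mild enough that the single stereocentre, which ends up alpha to a carbonyl, does not racemise.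

8 is cut at the O–allyl bond to 6 and 7, and 6 is traced through 2 to 1 by re-forming the cyclobutane bond between the carbonyl alpha-carbon and the CMe2 carbon. 1 supplies the absolute configuration and the gem-dimethyl carbinol carbon. The ether must be made before the dione exists and without base, and the enol derivative 2 must never equilibrate, since its two regioisomers are enantiomers.

## Other disconnections considered

Alternative 1: The cage is cut at the C7–O bond of the oxygenated bridgehead and at C1–C10. This leads back to the dearomatised benzofuranone A2, a 7a-prenyl-2,3-dihydrobenzofuran-7(7aH)-one with an iodomethyl group on C3, a silyloxy group on C6 and the ester on C4. In the forward key step 4-methoxybenzyl alkoxide would add to the ring-fusion carbon, which is delta to the ketone and beta to the ester. The dienolate so formed would be alkylated at its silyloxy-bearing alpha-carbon by the iodomethyl arm (6-exo-tet) to give A1. In its favour, two bonds and the bicyclo[2.2.2]octene arise in one flask, and the bridgehead oxygen arrives protected and orthogonal to the silyl ether. The ring-closing event is an intramolecular alkylation, which is more dependable than the intermolecular Michael–aldol reaction with 20 used here; on this point the alternative is the better plan. Against it, the prenylated quaternary carbon and the iodomethyl methine must both be in place, in the correct relative and absolute sense, before the cascade. The hardest centre is thus moved into an enantioselective alkylative dearomatisation for which the substrate offers no built-in control. Cyclohexa-2,4-dienones of this kind also tend to dimerise by [4+2] cycloaddition, the alkoxide must prefer 1,6-addition over 1,2-addition and transesterification, and a hindered bridgehead 4-methoxybenzyl ether must later be cleaved oxidatively beside two electron-rich alkenes. Compared with the chosen plan the mechanistic risk of the ring closure is lower, but the stereochemical risk is higher, because the chosen plan takes its absolute configuration from 1 and relays it through a tether-enforced cis bridge. Step economy is judged about equal: the cascade saves the alpha-oxygenation and annulation steps but requires the synthesis and dearomatisation of A2 and a deprotection.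

Alternative 2: The cut is the C1–C2 bond between the bridgehead carbinol and the ketone. This leads to keto aldehyde A4, in which the aldehyde sits on the prenylated tetrahydrofuran carbon and a cis-fused cyclohexenone carries the ester. In the forward key step an N-heterocyclic carbene would convert the aldehyde into an acyl-anion equivalent that adds to the ring ketone (6-exo-trig aldehyde–ketone benzoin) to give ketol A3. In its favour, the tertiary alpha-ketol is formed directly, free, with the only configuration the cage allows, under catalytic and nearly neutral conditions. No enolate oxidation and no protecting group at that oxygen are needed; here the alternative is better than the chosen plan, which spends two steps and a later deprotection on this oxygen. The competing Stetter additions would be 4-exo or 5-endo and are therefore geometrically poor. Against it, the aldehyde is neopentyl-like and alpha-oxygenated, so the Breslow intermediate should form slowly, the acceptor is a conjugated and deactivated enone carbonyl, and the benzoin step is reversible, so the open form may be preferred. Above all, A4 already contains the fully substituted C3 with its ether oxygen, so the alternative presupposes a solution to the central problem; the oxonium ylide shift of the chosen plan could even be used to make it. Mechanistically the two plans are equal in that both close the last carbocycle by addition to a ketone inside a pre-formed oxabicycle. In step economy the alternative is worse, because C3 needs a one-carbon aldehyde handle and the cyclohexenone has to be built separately.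

Alternative 3: The cut is the C8=C9 double bond, replaced retrosynthetically by a CH2–SO2–C(Cl)(CO2Me) bridge between C1 and C7. The precursor is the alpha-chloro sulfone A6, a 3-thiabicyclo[3.2.2]nonane S,S-dioxide fused to the tetrahydrofuran. In the forward key step base would deprotonate the sulfone CH2, the carbanion would displace chloride from the ester-bearing carbon (3-exo-tet), and the episulfone would lose SO2 to give enoate A5. In its favour, the position of the alkene is unambiguous, the ketone of A6 has no alpha-hydrogen, and loss of SO2 is irreversible, which is better than a reversible aldol closure. The two bridgehead oxygens carry different silyl groups, so the one needed for the spiro closure can be freed selectively; on this point it is the equal of the chosen plan. Against it, the displacement must occur at a fully substituted carbon next to a quaternary bridgehead, and the contraction from a three-atom to a two-atom bridge raises strain. Making A6 needs two C–S bonds at neopentyl positions, oxidation of a sulfide beside a prenyl alkene and a chlorination. As in alternative 2, the quaternary C3 must already exist. Compared with the chosen plan the ring-forming event is more predictable, but the route is clearly longer and gives no answer for C3.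

Key step: step 7

Remark: (1S,5R)-(−)-nopinone 1 is taken as purchasable; otherwise it is one ozonolysis away from (+)-β-pinene.
Remark: the natural configuration at the ring A spiro carbon and at the adjacent CH(prenyl) carbon is assumed to be the thermodynamically preferred one, since both centres are set reversibly in step 18.
Remark on the structure check: 12 (S) and 14 (1S,5S) map centre for centre onto the target cage and onto 1, so no descriptor needed correction. Two weaknesses of the most direct way to 12 were removed. Base-mediated O-allylation of the tertiary alcohol at the 1,3-dione stage (competing dione alkylation, retro-aldol loss of acetone) is replaced by acid-catalysed allylation at the enone stage. The dione is then made without zerovalent palladium, which could transfer the allyl group from the ether to the acidic dione.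

## Steps

Step 1
Reactants: 1 (1S,5R)-(−)-nopinone
Product: 2 (R)-4-(2-acetoxypropan-2-yl)cyclohex-1-en-1-yl acetate
Conditions: Ac2O, Zn(OAc)2 (cat.), BF3·OEt2 (cat.), 0 °C → rt
Reagents that add atoms: acetic anhydride, CC(=O)OC(C)=O
Why: Lewis-acid activation of the ketone breaks the strained cyclobutane bond between the alpha-carbon and the CMe2 carbon (acid-promoted cyclobutyl ketone fragmentation); acetate captures the tertiary cation and the enolate oxygen is acetylated, so the enol double bond lies only on the side of the broken bond. The untouched methine stereocentre and this regiodefined enol acetate make 2 a single enantiomer.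

Step 2
Reactants: 2 (R)-4-(2-acetoxypropan-2-yl)cyclohex-1-en-1-yl acetate
Product: 6 (R)-4-(2-hydroxypropan-2-yl)cyclohex-2-en-1-one, via dilithium enolate alkoxide 3 (not isolated), via alpha-selanyl ketone 4 (not isolated), via selenoxide 5 (not isolated)
Conditions: MeLi (4.2 equiv), THF, −78 → 0 °C; PhSeBr (1.05 equiv), −78 °C; AcOH, then 30% H2O2, 0 °C → rt
Reagents that add atoms: none
Why: MeLi cleaves both acetates and releases the lithium enolate regiospecifically without equilibration; enolate selenenylation followed by selenoxide syn-elimination can only take a hydrogen from C3, so the alkene forms towards the stereocentre, which is not touched. The tertiary alcohol is unmasked in the same operation, which avoids a basic deacetylation of the racemisation-prone enone.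

Step 3
Reactants: 6 (R)-4-(2-hydroxypropan-2-yl)cyclohex-2-en-1-one; 7 allyl 2,2,2-trichloroacetimidate
Product: 8 (R)-4-[2-(allyloxy)propan-2-yl]cyclohex-2-en-1-one
Conditions: TfOH (5 mol %), CH2Cl2–cyclohexane 1:2, 0 °C → rt
Reagents that add atoms: none
Why: Acid-catalysed etherification with a trichloroacetimidate allylates the hindered tertiary alcohol without base, so neither vinylogous retro-aldol loss of acetone nor gamma-deprotonation of the enone (racemisation) can occur; formation of trichloroacetamide drives the reaction.

Step 4
Reactants: 8 (R)-4-[2-(allyloxy)propan-2-yl]cyclohex-2-en-1-one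
Product: 10 (3R,4R)-4-[2-(allyloxy)propan-2-yl]-3-hydroxycyclohexan-1-one, via beta-boryl ketone 9 (not isolated)
Conditions: B2pin2 (1.1 equiv), CuCl (3 mol %), Xantphos (3 mol %), NaOtBu (6 mol %), MeOH (2 equiv), THF, rt; then NaBO3·4H2O, THF–H2O, rt
Reagents that add atoms: sodium perborate tetrahydrate, [Na+].[O-]OB=O.O.O.O.O
Why: Copper-catalysed conjugate borylation puts boron on the beta-carbon anti to the side chain and perborate oxidises the C–B bond with retention; only the electron-poor enone alkene reacts, the allyl ether is inert. The new carbinol centre is of no consequence because it becomes a carbonyl in step 5.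

Step 5
Reactants: 10 (3R,4R)-4-[2-(allyloxy)propan-2-yl]-3-hydroxycyclohexan-1-one
Product: 11 (S)-4-[2-(allyloxy)propan-2-yl]cyclohexane-1,3-dione
Conditions: IBX (1.5 equiv), EtOAc, 75 °C
Reagents that add atoms: none
Why: IBX oxidation of a beta-hydroxy ketone gives the 1,3-dione without touching the terminal alkene; the neutral conditions leave the C4 stereocentre, now alpha to a carbonyl of an enolised dione, intact.

Step 6
Reactants: 11 (S)-4-[2-(allyloxy)propan-2-yl]cyclohexane-1,3-dione
Product: 12 (S)-4-[2-(allyloxy)propan-2-yl]-2-diazocyclohexane-1,3-dione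
Conditions: 4-acetamidobenzenesulfonyl azide (1.1 equiv), Et3N, MeCN, 0 °C → rt
Reagents that add atoms: 4-acetamidobenzenesulfonyl azide, CC(=O)Nc1ccc(cc1)S(=O)(=O)N=[N+]=[N-]
Why: Regitz diazo transfer to C2 of the dione; the dione monoanion does not enolise further towards C4, so the stereocentre holds.

Step 7
Reactants: 12 (S)-4-[2-(allyloxy)propan-2-yl]-2-diazocyclohexane-1,3-dione
Product: 14 (1S,5S)-5-allyl-7,7-dimethyl-6-oxabicyclo[3.2.1]octane-4,8-dione, via oxonium ylide 13 (not isolated)
Conditions: Rh2(OAc)4 (2 mol %), CH2Cl2, 40 °C, slow addition of 12 (final 0.01 M)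
Reagents that add atoms: none
Why: Rh2(OAc)4 expels N2 from 12 and gives an electrophilic acceptor/acceptor carbenoid at C2 whose vacant orbital points along the axial direction of the flattened dione ring. The ether oxygen of the axial C4 side chain attacks it in a 5-exo sense (lone pair on the carbenoid carbon), closing a tetrahydrofuran-3-one ring that is the O6–C7 bridge of the 6-oxabicyclo[3.2.1]octane, to give ylide 13, which probably stays carbon-bound to rhodium because a bridgehead carbanion cannot conjugate with either carbonyl. The allyl group then moves from the oxonium oxygen to carbon through a five-centre [2,3]-sigmatropic transition state (a [1,2]-shift of unsubstituted allyl would give the same product), forming the C5–CH2 bond and releasing the catalyst. The closest known reaction type is the rhodium- or copper-catalysed cyclisation of allyloxy-substituted diazo ketones and diazo keto esters to 2-allyl-tetrahydrofuran-3-ones through oxonium ylides. The new quaternary centre C5 (cage C3) is controlled entirely by the C4 stereocentre of 12 (C1 of 14): a one-carbon tether can only bridge the six-membered ring cis, and the allyl group takes the only remaining exo position. The selectivities needed are ylide formation over 1,5 C–H insertion into the gem-dimethyl groups, over insertion into the OCH2 group, over cyclopropanation of the remote alkene (which would need a seven-membered ring) and over Wolff ring contraction; the five-membered approach of a basic sp3 oxygen to a strongly electrophilic dione carbenoid, slow addition at low concentration and, if needed, the less insertion-prone Cu(hfacac)2 secure this. The single stereocentre is alpha to a ketone, so the neutral conditions of the step also protect it from epimerisation.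

Step 8
Reactants: 14 (1S,5S)-5-allyl-7,7-dimethyl-6-oxabicyclo[3.2.1]octane-4,8-dione
Product: 15 (1S,5S)-5-allyl-4-[(tert-butyldimethylsilyl)oxy]-7,7-dimethyl-6-oxabicyclo[3.2.1]oct-3-en-8-one
Conditions: TBSOTf (1.2 equiv), Et3N (2 equiv), CH2Cl2, −20 → 0 °C
Reagents that add atoms: tert-butyldimethylsilyl trifluoromethanesulfonate, CC(C)(C)[Si](C)(C)OS(=O)(=O)C(F)(F)F
Why: Soft enolisation and O-silylation; C3 is the only enolisable position (C1 is a bridgehead, C5 is quaternary), so only one silyl enol ether can form.

Step 9
Reactants: 15 (1S,5S)-5-allyl-4-[(tert-butyldimethylsilyl)oxy]-7,7-dimethyl-6-oxabicyclo[3.2.1]oct-3-en-8-one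
Product: 17 (1S,3R,5R)-5-allyl-3-[(tert-butyldimethylsilyl)oxy]-7,7-dimethyl-6-oxabicyclo[3.2.1]octane-4,8-dione, via silyloxy epoxide 16 (not isolated)
Conditions: mCPBA (1.05 equiv), CH2Cl2, −20 → 0 °C
Reagents that add atoms: 3-chloroperoxybenzoic acid, OOC(=O)c1cccc(Cl)c1
Why: Rubottom oxidation: the electron-rich silyl enol ether is epoxidised much faster than the terminal alkene, from the face of the one-carbon C8 bridge because the other face is shielded by a C7 methyl group, and the carboxylic acid formed opens the silyloxy epoxide with 1,4-silyl migration to the alpha-silyloxy ketone. The C3 configuration is immaterial because C3 is enolised again in step 11.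

Step 10
Reactants: 17 (1S,3R,5R)-5-allyl-3-[(tert-butyldimethylsilyl)oxy]-7,7-dimethyl-6-oxabicyclo[3.2.1]octane-4,8-dione; 18 2-methylbut-2-ene
Product: 19 (1S,3R,5R)-3-[(tert-butyldimethylsilyl)oxy]-7,7-dimethyl-5-(3-methylbut-2-en-1-yl)-6-oxabicyclo[3.2.1]octane-4,8-dione
Conditions: second-generation Grubbs catalyst RuCl2(=CHPh)(H2IMes)(PCy3) (5 mol %), 18 (excess)/CH2Cl2, 40 °C
Reagents that add atoms: none
Why: Olefin cross-metathesis of a terminal alkene with excess 2-methylbut-2-ene is the standard allyl-to-prenyl conversion; ketones and silyl ethers are tolerated and propene escapes.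

Step 11
Reactants: 19 (1S,3R,5R)-3-[(tert-butyldimethylsilyl)oxy]-7,7-dimethyl-5-(3-methylbut-2-en-1-yl)-6-oxabicyclo[3.2.1]octane-4,8-dione; 20 methyl propiolate
Product: 23 methyl (1R,3R,6R,7S)-1-[(tert-butyldimethylsilyl)oxy]-7-hydroxy-5,5-dimethyl-3-(3-methylbut-2-en-1-yl)-2-oxo-4-oxatricyclo[4.3.1.0^3,7]dec-8-ene-8-carboxylate, via lithium enolate 21 (not isolated), via vinyllithium adduct 22 (not isolated)
Conditions: LiN(iPr)2 (1.05 equiv), THF, −78 °C; 20 (1.2 equiv), −78 → −30 °C; AcOH
Reagents that add atoms: none
Why: Michael-initiated ring closure: the only possible enolate adds through carbon to the beta-carbon of the alkynoate on the face of the one-carbon carbonyl bridge (the other face is blocked by the gem-dimethyl ether bridge), and the resulting vinyl anion/allenolate attacks that carbonyl intramolecularly (aldol, six-membered ring through a boat) to close the bicyclo[2.2.2]octene. Cage C1 is set by this facial selectivity and cage C7 by the tether, which can reach only one carbonyl face; C3 and C6 are carried from 14.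

Step 12
Reactants: 23 methyl (1R,3R,6R,7S)-1-[(tert-butyldimethylsilyl)oxy]-7-hydroxy-5,5-dimethyl-3-(3-methylbut-2-en-1-yl)-2-oxo-4-oxatricyclo[4.3.1.0^3,7]dec-8-ene-8-carboxylate
Product: 24 (1R,3R,6R,7S)-1-[(tert-butyldimethylsilyl)oxy]-7-hydroxy-5,5-dimethyl-3-(3-methylbut-2-en-1-yl)-2-oxo-4-oxatricyclo[4.3.1.0^3,7]dec-8-ene-8-carboxylic acid
Conditions: Me3SnOH (5 equiv), 1,2-dichloroethane, 80 °C; then 5% aq. HCl
Reagents that add atoms: trimethyltin hydroxide, C[Sn](C)(C)O
Why: Trimethyltin hydroxide cleaves methyl esters under essentially neutral conditions, so the beta-hydroxy ketone of the cage (retro-aldol) and the silyl ether are not exposed to hydroxide.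

Step 13
Reactants: 24 (1R,3R,6R,7S)-1-[(tert-butyldimethylsilyl)oxy]-7-hydroxy-5,5-dimethyl-3-(3-methylbut-2-en-1-yl)-2-oxo-4-oxatricyclo[4.3.1.0^3,7]dec-8-ene-8-carboxylic acid
Product: 25 (1R,3R,6R,7S)-1,7-dihydroxy-5,5-dimethyl-3-(3-methylbut-2-en-1-yl)-2-oxo-4-oxatricyclo[4.3.1.0^3,7]dec-8-ene-8-carboxylic acid
Conditions: 48% aq. HF, MeCN, 0 °C → rt
Reagents that add atoms: none
Why: Acidic fluoride desilylation; both tertiary alcohols are bridgeheads and cannot ionise, and acidic conditions avoid the alkoxide of the alpha-ketol that could trigger an acyloin shift.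

Step 14
Reactants: 26 2,6-dimethoxy-1,4-benzoquinone
Product: 27 2-hydroxy-6-methoxy-1,4-benzoquinone
Conditions: NaOH (1.05 equiv, 0.5 M aq.), THF, 0 °C → rt, degassed; then 1 M HCl
Reagents that add atoms: sodium hydroxide, [Na+].[OH-]
Why: Hydroxide adds to a methoxy-bearing carbon of the vinylogous ester and expels methoxide (addition–elimination); the vinylogous carboxylate formed deactivates the ring, so the second methoxy group should be retained.

Step 15
Reactants: 27 2-hydroxy-6-methoxy-1,4-benzoquinone; 28 3-methylbut-2-enal
Product: 30 7-methoxy-2,2-dimethyl-2H-chromene-5,8-dione, via oxatriene 29 (not isolated)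
Conditions: ethylenediammonium diacetate (10 mol %), toluene, 80 °C
Reagents that add atoms: none
Why: Knoevenagel condensation at the nucleophilic C3 of the vinylogous acid followed by oxa-6π electrocyclisation of the 1-oxatriene, the chromene annulation known for 2-hydroxy-1,4-quinones and enals; closure through the former hydroxyl oxygen leaves the more stable para-quinone, and reversibility of the electrocyclisation lets this isomer accumulate.

Step 16
Reactants: 30 7-methoxy-2,2-dimethyl-2H-chromene-5,8-dione
Product: 31 7-hydroxy-2,2-dimethyl-2H-chromene-5,8-dione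
Conditions: NaOH (1.1 equiv, 0.5 M aq.), THF, 0 °C → rt; then 1 M HCl
Reagents that add atoms: sodium hydroxide, [Na+].[OH-]
Why: The same addition–elimination at the unhindered methoxy-bearing C7; attack at the tetrasubstituted pyran carbon C8a is slower and would be reversible.

Step 17
Reactants: 31 7-hydroxy-2,2-dimethyl-2H-chromene-5,8-dione; 32 prenyl bromide
Product: 33 7-hydroxy-2,2-dimethyl-6-(3-methylbut-2-en-1-yl)-2H-chromene-5,8-dione
Conditions: LiH (1.1 equiv), DMSO, rt; 32 (1.2 equiv); then 1 M HCl
Reagents that add atoms: none
Why: C-alkylation of the ambident lithium quinone-olate at C6, the reaction type used for prenylation of 2-hydroxy-1,4-naphthoquinone; the tightly bound lithium oxygen in DMSO biases towards carbon, with O-prenylation as the competing path.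

Step 18
Reactants: 25 (1R,3R,6R,7S)-1,7-dihydroxy-5,5-dimethyl-3-(3-methylbut-2-en-1-yl)-2-oxo-4-oxatricyclo[4.3.1.0^3,7]dec-8-ene-8-carboxylic acid; 33 7-hydroxy-2,2-dimethyl-6-(3-methylbut-2-en-1-yl)-2H-chromene-5,8-dione
Product: 35 CNP0222516.1 (spiro acylal lactone; ring A 6S and 7S; cage 1R 3R 6S 7S), via acyloxyquinone 34 (not isolated)
Conditions: EDC·HCl (1.3 equiv), DMAP (0.2 equiv), 4 Å MS, CH2Cl2, 0 °C → rt; then CSA (0.5 equiv), rt
Reagents that add atoms: none
Why: Steglich-type O-acylation of the vinylogous acid hydroxyl of 33 gives 34 at O7 (the para-quinone ester is the more stable tautomer and O5 is flanked by the pyran and the prenyl group); acid then promotes 6-exo-trig oxa-Michael addition of the cage C7 hydroxyl to the acyloxy-bearing ring A carbon C7, which is beta to the C5 carbonyl, followed by ketonisation at C6. Both new centres are under thermodynamic control, since the ketal-type C–O bond forms reversibly and C6–H is enolisable; the prenyl group is expected to settle trans to the cage oxygen, and the cage fixes its own centres.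

## Compound list

1 | (1S,5R)-(−)-nopinone, (1S,5R)-6,6-dimethylbicyclo[3.1.1]heptan-2-one | CC1(C)[C@@H]2CCC(=O)[C@H]1C2 | starting material
2 | (R)-4-(2-acetoxypropan-2-yl)cyclohex-1-en-1-yl acetate | CC(=O)OC1=CC[C@@H](CC1)C(C)(C)OC(C)=O | intermediate
3 | dilithium (R)-4-(2-oxidopropan-2-yl)cyclohex-1-en-1-olate | [Li+].[Li+].[O-]C1=CC[C@@H](CC1)C(C)(C)[O-] | intermediate
4 | (4R)-4-(2-hydroxypropan-2-yl)-2-(phenylselanyl)cyclohexan-1-one (C2 epimers) | O=C1CC[C@@H](C(C)(C)O)CC1[Se]c1ccccc1 | intermediate
5 | (4R)-4-(2-hydroxypropan-2-yl)-2-(phenylseleninyl)cyclohexan-1-one | O=C1CC[C@@H](C(C)(C)O)CC1[Se](=O)c1ccccc1 | intermediate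
6 | (R)-4-(2-hydroxypropan-2-yl)cyclohex-2-en-1-one | O=C1CC[C@@H](C(C)(C)O)C=C1 | intermediate
7 | allyl 2,2,2-trichloroacetimidate | C=CCOC(=N)C(Cl)(Cl)Cl | starting material
8 | (R)-4-[2-(allyloxy)propan-2-yl]cyclohex-2-en-1-one | O=C1CC[C@@H](C(C)(C)OCC=C)C=C1 | intermediate
9 | (3R,4R)-4-[2-(allyloxy)propan-2-yl]-3-(4,4,5,5-tetramethyl-1,3,2-dioxaborolan-2-yl)cyclohexan-1-one (trans) | O=C1CC[C@@H](C(C)(C)OCC=C)[C@H](B2OC(C)(C)C(C)(C)O2)C1 | intermediate
10 | (3R,4R)-4-[2-(allyloxy)propan-2-yl]-3-hydroxycyclohexan-1-one (trans) | O=C1CC[C@@H](C(C)(C)OCC=C)[C@H](O)C1 | intermediate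
11 | (S)-4-[2-(allyloxy)propan-2-yl]cyclohexane-1,3-dione | O=C1CC[C@@H](C(C)(C)OCC=C)C(=O)C1 | intermediate
12 | (S)-4-[2-(allyloxy)propan-2-yl]-2-diazocyclohexane-1,3-dione | C1C[C@@H](C(C)(C)OCC=C)C(=O)C(=[N+]=[N-])C1=O | intermediate
13 | bicyclic allyloxonium ylide, (1S)-6-allyl-7,7-dimethyl-4,8-dioxo-6-oxoniabicyclo[3.2.1]octan-5-ide | C=CC[O+]1[C-]2C(=O)CC[C@H](C2=O)C1(C)C | intermediate
14 | (1S,5S)-5-allyl-7,7-dimethyl-6-oxabicyclo[3.2.1]octane-4,8-dione | C1C[C@H]2C(C)(C)O[C@@](CC=C)(C1=O)C2=O | intermediate
15 | (1S,5S)-5-allyl-4-[(tert-butyldimethylsilyl)oxy]-7,7-dimethyl-6-oxabicyclo[3.2.1]oct-3-en-8-one | CC(C)(C)[Si](C)(C)OC1=CC[C@H]2C(C)(C)O[C@]1(CC=C)C2=O | intermediate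
16 | 3,4-epoxide of 15 on the face of the C8 bridge (silyloxy epoxide) | CC(C)(C)[Si](C)(C)O[C@@]12O[C@@H]1C[C@H]3C(C)(C)O[C@]2(CC=C)C3=O | intermediate
17 | (1S,3R,5R)-5-allyl-3-[(tert-butyldimethylsilyl)oxy]-7,7-dimethyl-6-oxabicyclo[3.2.1]octane-4,8-dione | CC(C)(C)[Si](C)(C)O[C@@H]1C[C@H]2C(C)(C)O[C@@](CC=C)(C1=O)C2=O | intermediate
18 | 2-methylbut-2-ene | CC=C(C)C | starting material
19 | (1S,3R,5R)-3-[(tert-butyldimethylsilyl)oxy]-7,7-dimethyl-5-(3-methylbut-2-en-1-yl)-6-oxabicyclo[3.2.1]octane-4,8-dione | CC(C)(C)[Si](C)(C)O[C@@H]1C[C@H]2C(C)(C)O[C@@](CC=C(C)C)(C1=O)C2=O | intermediate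
20 | methyl propiolate | C#CC(=O)OC | starting material
21 | lithium enolate of 19 (C3=C4 enolate) | [Li+].[O-]C1=C(O[Si](C)(C)C(C)(C)C)C[C@H]2C(C)(C)O[C@]1(CC=C(C)C)C2=O | intermediate
22 | vinyllithium (allenolate) Michael adduct of 21 and 20 | [Li+].COC(=O)[C-]=C[C@]1(O[Si](C)(C)C(C)(C)C)C[C@H]2C(C)(C)O[C@@](CC=C(C)C)(C1=O)C2=O | intermediate
23 | methyl (1R,3R,6R,7S)-1-[(tert-butyldimethylsilyl)oxy]-7-hydroxy-5,5-dimethyl-3-(3-methylbut-2-en-1-yl)-2-oxo-4-oxatricyclo[4.3.1.0^3,7]dec-8-ene-8-carboxylate | COC(=O)C1=C[C@]3(O[Si](C)(C)C(C)(C)C)C[C@H]4C(C)(C)O[C@@](CC=C(C)C)(C3=O)[C@@]14O | intermediate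
24 | (1R,3R,6R,7S)-1-[(tert-butyldimethylsilyl)oxy]-7-hydroxy-5,5-dimethyl-3-(3-methylbut-2-en-1-yl)-2-oxo-4-oxatricyclo[4.3.1.0^3,7]dec-8-ene-8-carboxylic acid | OC(=O)C1=C[C@]3(O[Si](C)(C)C(C)(C)C)C[C@H]4C(C)(C)O[C@@](CC=C(C)C)(C3=O)[C@@]14O | intermediate
25 | (1R,3R,6R,7S)-1,7-dihydroxy-5,5-dimethyl-3-(3-methylbut-2-en-1-yl)-2-oxo-4-oxatricyclo[4.3.1.0^3,7]dec-8-ene-8-carboxylic acid | OC(=O)C1=C[C@]3(O)C[C@H]4C(C)(C)O[C@@](CC=C(C)C)(C3=O)[C@@]14O | intermediate
26 | 2,6-dimethoxy-1,4-benzoquinone | COC1=CC(=O)C=C(OC)C1=O | starting material
27 | 2-hydroxy-6-methoxy-1,4-benzoquinone | COC1=CC(=O)C=C(O)C1=O | intermediate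
28 | 3-methylbut-2-enal | CC(C)=CC=O | starting material
29 | 6-methoxy-3-(3-methylbut-2-en-1-ylidene)cyclohex-5-ene-1,2,4-trione (1-oxatriene) | COC1=CC(=O)C(=CC=C(C)C)C(=O)C1=O | intermediate
30 | 7-methoxy-2,2-dimethyl-2H-chromene-5,8-dione | COC1=CC(=O)C2=C(OC(C)(C)C=C2)C1=O | intermediate
31 | 7-hydroxy-2,2-dimethyl-2H-chromene-5,8-dione | OC1=CC(=O)C2=C(OC(C)(C)C=C2)C1=O | intermediate
32 | prenyl bromide, 1-bromo-3-methylbut-2-ene | CC(C)=CCBr | starting material
33 | 7-hydroxy-2,2-dimethyl-6-(3-methylbut-2-en-1-yl)-2H-chromene-5,8-dione | CC(C)=CCC1=C(O)C(=O)C2=C(C=CC(C)(C)O2)C1=O | intermediate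
34 | 2,2-dimethyl-6-(3-methylbut-2-en-1-yl)-5,8-dioxo-2H-chromen-7-yl ester of acid 25 (acyloxyquinone) | CC(C)=CCC1=C(OC(=O)C3=C[C@]4(O)C[C@H]5C(C)(C)O[C@@](CC=C(C)C)(C4=O)[C@@]35O)C(=O)C2=C(C=CC(C)(C)O2)C1=O | intermediate
35 | CNP0222516.1: spiro 1,3-dioxan-4-one joining ring A C7 of (6S,7S)-2,2-dimethyl-6-prenyl-6,7-dihydro-2H-chromene-5,8-dione to the C8 carboxyl and C7 oxygen of the (1R,3R,6S,7S)-1-hydroxy-5,5-dimethyl-3-prenyl-4-oxatricyclo[4.3.1.0^3,7]dec-8-en-2-one cage | CC(C)=CC[C@H]1C(=O)C2=C(OC(C)(C)C=C2)C(=O)[C@@]12OC(=O)C1=C[C@]3(O)C[C@H]4C(C)(C)O[C@@](CC=C(C)C)(C3=O)[C@@]14O2 | target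

## Step count and least certain steps

Total: 18 steps. Longest linear sequence: 14 steps (steps 1–13 and 18); the ring A branch is steps 14–17.

Step 7 (key step). The most likely failure is diversion of the carbenoid into C–H insertion at a methyl or the OCH2 group, or into Wolff ring contraction. The ylide carbon becomes a bridgehead that gains no enolate stabilisation, which may slow ylide formation or make it reversible. Fallback without a carbene, from 6 back to 14: 6 is taken through the conditions of step 4 to (3R,4R)-3-hydroxy-4-(2-hydroxypropan-2-yl)cyclohexan-1-one F1 and oxidised with IBX to (S)-4-(2-hydroxypropan-2-yl)cyclohexane-1,3-dione F2. Tsuji–Trost C-allylation with allyl acetate and Pd(PPh3)4 (zerovalent palladium) gives (4S)-2-allyl-4-(2-hydroxypropan-2-yl)cyclohexane-1,3-dione F3. Oxidative etherification with PhI(OAc)2 (trivalent iodine; the tertiary alcohol attacks C2 of the iodine-bound enolate) closes the same cis-bridged ether and rejoins the route at 14.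

Step 11. Three processes threaten it: proton transfer from the acetylenic C–H of 20 to enolate 21, which would return 19; O-attack of the hindered, fully substituted enolate on 20; and protonation of the vinyl anion before it reaches the carbonyl. Deprotonation of the shielded C3–H may also be slow. Fallback from 19 back to 23 without an alkyne: Michael–aldol reaction of the same enolate with methyl acrylate (LiN(iPr)2, THF, −78 °C) gives the saturated cage ester methyl 1-[(tert-butyldimethylsilyl)oxy]-7-hydroxy-5,5-dimethyl-3-prenyl-2-oxo-4-oxatricyclo[4.3.1.0^3,7]decane-8-carboxylate F4. Its alkoxide/ester-enolate dianion (LiN(iPr)2, 2.2 equiv) is selenenylated with PhSeBr to the 8-(phenylselanyl) ester F5, and H2O2 oxidation with selenoxide syn-elimination towards C9 gives 23.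

Step 18. The activated ester 34 may be lost by acyl transfer or hydrolysis before the hindered tertiary alcohol adds. Once closed, base can open the acylal by beta-elimination of the carboxylate from the ring A enolate, and the spiro carbon may equilibrate to a mixture of epimers. Fallback that reverses the roles of the partners, from 33 and 25 back to 34: oxalyl chloride with catalytic DMF converts 33 into the vinylogous acid chloride 7-chloro-2,2-dimethyl-6-(3-methylbut-2-en-1-yl)-2H-chromene-5,8-dione F6. The caesium carboxylate of 25 (Cs2CO3, one equivalent, MeCN) substitutes chloride by addition–elimination at ring A C7, so no carbodiimide and no nucleophilic amine are present. This rejoins the route at 34, which is closed to 35 with CSA as in step 18.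

Step 3. Acid may ionise the tertiary alcohol, with elimination to the achiral isopropylidene dienone, and the hindered hydroxyl may react slowly with the imidate. Fallback using a Williamson etherification on a carbonyl-free intermediate, from 2 back to 8: MeLi followed by TBSCl/HMPA silylates only the enolate oxygen and gives (R)-2-{4-[(tert-butyldimethylsilyl)oxy]cyclohex-3-en-1-yl}propan-2-ol F7. NaH and allyl bromide in THF give the allyl ether (R)-{4-[2-(allyloxy)propan-2-yl]cyclohex-1-en-1-yl}oxy(tert-butyl)dimethylsilane F8. Saegusa–Ito oxidation with Pd(OAc)2 (divalent palladium) in MeCN gives 8 with the alkene again on the side of the stereocentre.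

Step 17. O-alkylation of the ambident anion may outrun C-alkylation, and a second alkylation may follow. Fallback at the hydroquinone oxidation level, from 31 back to 33: Na2S2O4 reduces 31 to 2,2-dimethyl-2H-chromene-5,7,8-triol F9. Its only free aromatic carbon, flanked by two hydroxyl groups, is C-prenylated with 32 in aqueous KOH to 2,2-dimethyl-6-(3-methylbut-2-en-1-yl)-2H-chromene-5,7,8-triol F10. Oxidation with air or Ag2O returns the hydroxyquinone 33.

## Further compounds

F1 | step 7 | (3R,4R)-3-hydroxy-4-(2-hydroxypropan-2-yl)cyclohexan-1-one | O=C1CC[C@@H](C(C)(C)O)[C@H](O)C1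
F2 | step 7 | (S)-4-(2-hydroxypropan-2-yl)cyclohexane-1,3-dione | O=C1CC[C@@H](C(C)(C)O)C(=O)C1
F3 | step 7 | (4S)-2-allyl-4-(2-hydroxypropan-2-yl)cyclohexane-1,3-dione (C2 epimers/enol) | C=CCC1C(=O)CC[C@@H](C(C)(C)O)C1=O
F4 | step 11 | methyl 1-[(tert-butyldimethylsilyl)oxy]-7-hydroxy-5,5-dimethyl-3-(3-methylbut-2-en-1-yl)-2-oxo-4-oxatricyclo[4.3.1.0^3,7]decane-8-carboxylate (C8 epimers) | COC(=O)C1C[C@]3(O[Si](C)(C)C(C)(C)C)C[C@H]4C(C)(C)O[C@@](CC=C(C)C)(C3=O)[C@@]14O
F5 | step 11 | methyl 1-[(tert-butyldimethylsilyl)oxy]-7-hydroxy-5,5-dimethyl-3-(3-methylbut-2-en-1-yl)-2-oxo-8-(phenylselanyl)-4-oxatricyclo[4.3.1.0^3,7]decane-8-carboxylate | COC(=O)C1([Se]c2ccccc2)C[C@]3(O[Si](C)(C)C(C)(C)C)C[C@H]4C(C)(C)O[C@@](CC=C(C)C)(C3=O)[C@@]14O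
F6 | step 18 | 7-chloro-2,2-dimethyl-6-(3-methylbut-2-en-1-yl)-2H-chromene-5,8-dione | CC(C)=CCC1=C(Cl)C(=O)C2=C(C=CC(C)(C)O2)C1=O
F7 | step 3 | (R)-2-{4-[(tert-butyldimethylsilyl)oxy]cyclohex-3-en-1-yl}propan-2-ol | CC(C)(C)[Si](C)(C)OC1=CC[C@@H](CC1)C(C)(C)O
F8 | step 3 | (R)-{4-[2-(allyloxy)propan-2-yl]cyclohex-1-en-1-yl}oxy(tert-butyl)dimethylsilane | CC(C)(C)[Si](C)(C)OC1=CC[C@@H](CC1)C(C)(C)OCC=C
F9 | step 17 | 2,2-dimethyl-2H-chromene-5,7,8-triol | Oc1cc(O)c2C=CC(C)(C)Oc2c1O
F10 | step 17 | 2,2-dimethyl-6-(3-methylbut-2-en-1-yl)-2H-chromene-5,7,8-triol | CC(C)=CCc1c(O)c(O)c2OC(C)(C)C=Cc2c1O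
A1 | alternative 1 | cage enoate with 4-methoxybenzyl ether at the oxygenated bridgehead and silyl ether at the carbinol bridgehead (methyl ester) | COC(=O)C1=C[C@]3(O[Si](C)(C)C(C)(C)C)C[C@H]4C(C)(C)O[C@@](CC=C(C)C)(C3=O)[C@@]14OCc1ccc(OC)cc1
A2 | alternative 1 | methyl 6-[(tert-butyldimethylsilyl)oxy]-3-(iodomethyl)-2,2-dimethyl-7a-(3-methylbut-2-en-1-yl)-7-oxo-2,3,7,7a-tetrahydrobenzofuran-4-carboxylate | COC(=O)C1=C2[C@@H](CI)C(C)(C)O[C@@]2(CC=C(C)C)C(=O)C(O[Si](C)(C)C(C)(C)C)=C1
A3 | alternative 2 | cage ketol with trimethylsilyl ether at the oxygenated bridgehead (methyl ester) | COC(=O)C1=C[C@]3(O)C[C@H]2C(C)(C)O[C@@](CC=C(C)C)(C3=O)[C@@]12O[Si](C)(C)C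
A4 | alternative 2 | methyl 2-formyl-3,3-dimethyl-2-(3-methylbut-2-en-1-yl)-5-oxo-7a-[(trimethylsilyl)oxy]-2,3,3a,4,5,7a-hexahydrobenzofuran-7-carboxylate (keto aldehyde) | COC(=O)C1=CC(=O)C[C@H]2C(C)(C)O[C@@](CC=C(C)C)(C=O)[C@@]12O[Si](C)(C)C
A5 | alternative 3 | cage enoate with tert-butyldimethylsilyl ether at the carbinol bridgehead and triethylsilyl ether at the oxygenated bridgehead (methyl ester) | COC(=O)C1=C[C@]3(O[Si](C)(C)C(C)(C)C)C[C@H]4C(C)(C)O[C@@](CC=C(C)C)(C3=O)[C@@]14O[Si](CC)(CC)CC
A6 | alternative 3 | sulfone-bridged precursor with CH2–SO2–C(Cl)(CO2Me) between the two bridgeheads (either epimer at the chlorinated carbon) | COC(=O)C1(Cl)S(=O)(=O)C[C@]3(O[Si](C)(C)C(C)(C)C)C[C@H]4C(C)(C)O[C@@](CC=C(C)C)(C3=O)[C@@]14O[Si](CC)(CC)CC
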